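**Retrosynthetic overview**
1. Tetronic acid ring (closed last): lactonisation of a γ-hydroxy-β-keto ester whose C3–C4 bond comes from an intermolecular aldol addition of the lithium enolate of methyl propanoate to α-silyloxy aldehyde 30, followed by oxidation.
2. C9–C10 of the diene: Suzuki coupling of (E)-alkenylboronate 28 (C4–C9) with (E)-alkenyl iodide 12 (C10–C18 plus furan).
3. Fragment 28: C6–C7 by Evans titanium-enolate Michael addition to tert-butyl acrylate (sets C7); C5–O by Evans enolate hydroxylation (sets C5); C8≡C9 by Ohira–Bestmann homologation.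
4. Fragment 12: (R)-citronellal supplies C15; the furan is attached by B-alkyl Suzuki coupling with 3-bromofuran; C10=C11 comes from Zr-catalysed carboalumination of an alkyne.
5. Ring order: the furan ring is bought pre-formed and attached in step 2; the tetronic acid ring is formed in the final step.

Assumption: atoms are numbered O1, C2 (lactone C=O), C3, C4, C5 in the tetronic acid and C6–C18 along the side chain (furan on C18); the target is (5R,7R,15R,8E,10E), drawn as its 4-hydroxy enol tautomer, and (R)-citronellal of ≥97 % ee is used.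

**Fragment 12 (C10–C18 and furan)**

Step 1
Reactants: 1 (R)-citronellal
Product: 2 (4R)-4,8-dimethylnona-1,7-diene
Conditions: Ph3PCH3Br, KOtBu, THF, 0 °C to rt
Reagents that add atoms: methyltriphenylphosphonium bromide, C[P+](c1ccccc1)(c1ccccc1)c1ccccc1.[Br-]
Why: Wittig methylenation gives the terminal alkene needed for hydroboration, and the stereocentre (β to the carbonyl) is not touched.

Step 2
Reactants: 2 (4R)-4,8-dimethylnona-1,7-diene; 3 3-bromofuran
Product: 5 3-[(4S)-4,8-dimethylnon-7-en-1-yl]furan, via B-alkyl-9-BBN borane 4 (not isolated)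
Conditions: 9-BBN (1.1 equiv), THF, 0 °C to rt; then 3, Pd(dppf)Cl2 (5 mol %), aq. K3PO4, DMF, 60 °C
Reagents that add atoms: none
Why: 9-BBN hydroborates only the monosubstituted alkene (anti-Markovnikov), and the B-alkyl borane then undergoes Suzuki–Miyaura sp3–sp2 coupling with the heteroaryl bromide.

Step 3
Reactants: 5 3-[(4S)-4,8-dimethylnon-7-en-1-yl]furan
Product: 6 (6S)-9-(furan-3-yl)-2,6-dimethylnonane-2,3-diol (both C3 epimers)
Conditions: K2OsO4·2H2O (1 mol %), NMO (1.3 equiv), acetone/H2O 4:1, 0 °C to rt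
Reagents that add atoms: N-methylmorpholine N-oxide, C[N+]1([O-])CCOCC1; water, O
Why: Upjohn dihydroxylation is much faster on the electron-rich trisubstituted alkene than on the aromatic furan, and the new carbinol centre is removed in step 4.

Step 4
Reactants: 6 (6S)-9-(furan-3-yl)-2,6-dimethylnonane-2,3-diol
Product: 8 (4S)-7-(furan-3-yl)-4-methylheptan-1-ol, via aldehyde 7 (not isolated)
Conditions: NaIO4, THF/pH 7 buffer, 0 °C to rt; filter; then NaBH4, MeOH, 0 °C
Reagents that add atoms: none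
Why: Periodate glycol cleavage gives the aldehyde and acetone, and borohydride reduction gives the primary alcohol under conditions harmless to the furan.

Step 5
Reactants: 8 (4S)-7-(furan-3-yl)-4-methylheptan-1-ol
Product: 9 (4S)-7-(furan-3-yl)-4-methylheptyl 4-methylbenzenesulfonate
Conditions: TsCl, Et3N, DMAP (cat.), CH2Cl2, 0 °C to rt
Reagents that add atoms: 4-toluenesulfonyl chloride, Cc1ccc(cc1)S(=O)(=O)Cl
Why: Sulfonylation turns the primary hydroxyl into a leaving group without acid or oxidant.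

Step 6
Reactants: 9 (4S)-7-(furan-3-yl)-4-methylheptyl 4-methylbenzenesulfonate
Product: 10 3-[(4R)-4-methylnon-8-yn-1-yl]furan
Conditions: LiC≡CH·H2NCH2CH2NH2 (3 equiv), DMSO, 15 °C to rt
Reagents that add atoms: lithium acetylide ethylenediamine complex, [Li+].[C-]#C.NCCN
Why: SN2 alkylation of lithium acetylide by the unhindered primary tosylate in DMSO gives the terminal alkyne (the descriptor changes only because of priority rules).

Step 7
Reactants: 10 3-[(4R)-4-methylnon-8-yn-1-yl]furan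
Product: 12 3-[(4S,8E)-9-iodo-4,8-dimethylnon-8-en-1-yl]furan, via (E)-alkenyldimethylalane 11 (not isolated)
Conditions: AlMe3 (2.5 equiv), Cp2ZrCl2 (25 mol %), CH2Cl2, 0 °C to rt; then I2, THF, –30 °C; aq. NaHCO3/Na2S2O3
Reagents that add atoms: trimethylaluminium, C[Al](C)C; iodine, II
Why: Negishi zirconium-catalysed carboalumination adds methyl and aluminium syn across the terminal alkyne with aluminium at the terminus, and iodinolysis with retention gives the (E)-trisubstituted alkenyl iodide.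

**Fragment 28 (C4–C9)**

Step 8
Reactants: 13 (4S)-4-benzyl-3-propanoyl-1,3-oxazolidin-2-one; 14 tert-butyl acrylate
Product: 16 tert-butyl (4R)-5-[(4S)-4-benzyl-2-oxo-1,3-oxazolidin-3-yl]-4-methyl-5-oxopentanoate, via dichloro(isopropoxy)titanium (Z)-enolate 15 (not isolated)
Conditions: TiCl4/Ti(OiPr)4 3:1 (gives TiCl3(OiPr), 1.05 equiv), iPr2NEt, CH2Cl2, 0 °C; then 14 (2 equiv), 0 °C
Reagents that add atoms: none
Why: Evans titanium-enolate Michael addition: the chelated (Z)-enolate is attacked by the acrylate on the face opposite the benzyl group, which sets C7 as (R), and the minor diastereomer is removed by chromatography or crystallisation.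

Step 9
Reactants: 16 tert-butyl (4R)-5-[(4S)-4-benzyl-2-oxo-1,3-oxazolidin-3-yl]-4-methyl-5-oxopentanoate
Product: 17 tert-butyl (4R)-5-hydroxy-4-methylpentanoate
Conditions: LiBH4 (1.2 equiv), H2O (1.2 equiv), Et2O, 0 °C
Reagents that add atoms: none
Why: Reductive cleavage of the auxiliary: the imide carbonyl is far more electrophilic than the hindered tert-butyl ester, so only it is reduced and the auxiliary is recovered.

Step 10
Reactants: 17 tert-butyl (4R)-5-hydroxy-4-methylpentanoate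
Product: 18 tert-butyl (4R)-4-methyl-5-oxopentanoate
Conditions: TEMPO (10 mol %), PhI(OAc)2 (1.1 equiv), CH2Cl2, rt
Reagents that add atoms: none
Why: Oxoammonium (TEMPO) oxidation stops at the aldehyde and is non-basic, so the α-stereocentre is not epimerised.

Step 11
Reactants: 18 tert-butyl (4R)-4-methyl-5-oxopentanoate
Product: 19 tert-butyl (4R)-4-methylhex-5-ynoate
Conditions: dimethyl (1-diazo-2-oxopropyl)phosphonate, K2CO3, MeOH, 0 °C to rt
Reagents that add atoms: dimethyl (1-diazo-2-oxopropyl)phosphonate, CC(=O)C(=[N+]=[N-])P(=O)(OC)OC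
Why: Seyferth–Gilbert homologation in its Ohira–Bestmann form converts the aldehyde into the terminal alkyne under mild carbonate conditions that leave the tert-butyl ester and the α-centre intact.

Step 12
Reactants: 19 tert-butyl (4R)-4-methylhex-5-ynoate
Product: 20 (4R)-4-methylhex-5-ynoic acid
Conditions: CF3CO2H/CH2Cl2 1:4, rt
Reagents that add atoms: none
Why: Acidolysis of the tert-butyl ester (loss of isobutene) is done here, where only a robust alkyne is present.

Step 13
Reactants: 20 (4R)-4-methylhex-5-ynoic acid; 21 (4R)-4-benzyl-1,3-oxazolidin-2-one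
Product: 23 (4R)-4-benzyl-3-[(4R)-4-methylhex-5-ynoyl]-1,3-oxazolidin-2-one, via mixed pivalic anhydride 22 (not isolated)
Conditions: PivCl, Et3N, THF, –20 °C; then 21, LiCl, rt
Reagents that add atoms: none
Why: N-acylation through the mixed anhydride: the oxazolidinone attacks the less hindered acyl carbon of the pivalic anhydride.

Step 14
Reactants: 23 (4R)-4-benzyl-3-[(4R)-4-methylhex-5-ynoyl]-1,3-oxazolidin-2-one
Product: 25 (4R)-4-benzyl-3-[(2R,4R)-2-hydroxy-4-methylhex-5-ynoyl]-1,3-oxazolidin-2-one, via sodium (Z)-enolate 24 (not isolated)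
Conditions: NaN(SiMe3)2 (1.1 equiv), THF, –78 °C; then 2-(phenylsulfonyl)-3-phenyloxaziridine (1.4 equiv), –78 °C; AcOH quench
Reagents that add atoms: 2-(benzenesulfonyl)-3-phenyloxaziridine, O=S(=O)(N1OC1c1ccccc1)c1ccccc1
Why: Evans asymmetric enolate hydroxylation with the Davis oxaziridine: oxygen is delivered to the chelated (Z)-enolate on the face opposite the benzyl group of the (R)-auxiliary, which sets C5 as (R) (typically ≥95:5, minor isomer separable).

Step 15
Reactants: 25 (4R)-4-benzyl-3-[(2R,4R)-2-hydroxy-4-methylhex-5-ynoyl]-1,3-oxazolidin-2-one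
Product: 26 methyl (2R,4R)-2-hydroxy-4-methylhex-5-ynoate
Conditions: MeMgBr (1.2 equiv), MeOH, CH2Cl2, 0 °C
Reagents that add atoms: methanol, CO
Why: Transesterification with methoxymagnesium bromide is assisted by chelation to the α-hydroxyl, cleaves the exocyclic acyl group selectively and does not epimerise C5.

Step 16
Reactants: 26 methyl (2R,4R)-2-hydroxy-4-methylhex-5-ynoate
Product: 27 methyl (2R,4R)-2-[(tert-butyldimethylsilyl)oxy]-4-methylhex-5-ynoate
Conditions: TBSCl, imidazole, DMF, rt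
Reagents that add atoms: tert-butyldimethylsilyl chloride, CC(C)(C)[Si](C)(C)Cl
Why: Silylation protects the C5 hydroxyl with a group that survives coupling, hydride and enolate steps and is released by fluoride at the end.

Step 17
Reactants: 27 methyl (2R,4R)-2-[(tert-butyldimethylsilyl)oxy]-4-methylhex-5-ynoate
Product: 28 methyl (2R,4R,5E)-2-[(tert-butyldimethylsilyl)oxy]-4-methyl-6-(4,4,5,5-tetramethyl-1,3,2-dioxaborolan-2-yl)hex-5-enoate
Conditions: B2pin2 (1.1 equiv), CuCl (5 mol %), Xantphos (5 mol %), NaOtBu (10 mol %), MeOH (2 equiv), THF, rt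
Reagents that add atoms: bis(pinacolato)diboron, CC1(C)OB(OC1(C)C)B1OC(C)(C)C(C)(C)O1
Why: Copper-catalysed hydroboration (syn borylcupration with boron at the terminus, then protonation by methanol) gives only the (E)-alkenylboronate.

**Union and end game**

Step 18
Reactants: 28 methyl (2R,4R,5E)-2-[(tert-butyldimethylsilyl)oxy]-4-methyl-6-(4,4,5,5-tetramethyl-1,3,2-dioxaborolan-2-yl)hex-5-enoate; 12 3-[(4S,8E)-9-iodo-4,8-dimethylnon-8-en-1-yl]furan
Product: 29 methyl (2R,4R,5E,7E,12R)-2-[(tert-butyldimethylsilyl)oxy]-15-(furan-3-yl)-4,8,12-trimethylpentadeca-5,7-dienoate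
Conditions: Pd(dppf)Cl2 (5 mol %), AsPh3 (10 mol %), Cs2CO3 (3 equiv), DMF/THF/H2O, rt
Reagents that add atoms: none
Why: Suzuki–Miyaura alkenyl–alkenyl coupling proceeds with retention at both partners and so gives the (8E,10E)-diene.

Step 19
Reactants: 29 methyl (2R,4R,5E,7E,12R)-2-[(tert-butyldimethylsilyl)oxy]-15-(furan-3-yl)-4,8,12-trimethylpentadeca-5,7-dienoate
Product: 30 (2R,4R,5E,7E,12R)-2-[(tert-butyldimethylsilyl)oxy]-15-(furan-3-yl)-4,8,12-trimethylpentadeca-5,7-dienal
Conditions: iBu2AlH (1.15 equiv), CH2Cl2, –78 °C; MeOH, then aq. KNaC4H4O6; used crude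
Reagents that add atoms: none
Why: Partial reduction of the α-silyloxy ester stops at the aluminium hemiacetal, which is stable at –78 °C and releases the aldehyde only on work-up.

Step 20
Reactants: 30 (2R,4R,5E,7E,12R)-2-[(tert-butyldimethylsilyl)oxy]-15-(furan-3-yl)-4,8,12-trimethylpentadeca-5,7-dienal; 31 methyl propanoate
Product: 33 methyl (4R,6R,7E,9E,14R)-4-[(tert-butyldimethylsilyl)oxy]-17-(furan-3-yl)-3-hydroxy-2,6,10,14-tetramethylheptadeca-7,9-dienoate (C2/C3 diastereomer mixture), via lithium enolate 32 (not isolated)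
Conditions: 31 (2.2 equiv), LiN(iPr)2 (2.0 equiv), THF, –78 °C; then 30, –78 °C; aq. NH4Cl
Reagents that add atoms: none
Why: Intermolecular aldol addition forms the C3–C4 bond faster than the aldehyde can be enolised at –78 °C, and the two new stereocentres are irrelevant because C4 is oxidised in step 21 and C3 becomes sp2 in step 22.

Step 21
Reactants: 33 methyl (4R,6R,7E,9E,14R)-4-[(tert-butyldimethylsilyl)oxy]-17-(furan-3-yl)-3-hydroxy-2,6,10,14-tetramethylheptadeca-7,9-dienoate
Product: 34 methyl (4R,6R,7E,9E,14R)-4-[(tert-butyldimethylsilyl)oxy]-17-(furan-3-yl)-2,6,10,14-tetramethyl-3-oxoheptadeca-7,9-dienoate (C2 epimers)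
Conditions: Dess–Martin periodinane (1.5 equiv), NaHCO3, CH2Cl2, 0 °C to rt
Reagents that add atoms: none
Why: Buffered Dess–Martin oxidation converts the β-hydroxy ester into the β-keto ester without touching the diene, the furan or the silyl ether.

Step 22
Reactants: 34 methyl (4R,6R,7E,9E,14R)-4-[(tert-butyldimethylsilyl)oxy]-17-(furan-3-yl)-2,6,10,14-tetramethyl-3-oxoheptadeca-7,9-dienoate
Product: 36 (5R)-5-[(2R,3E,5E,10R)-13-(furan-3-yl)-2,6,10-trimethyltrideca-3,5-dien-1-yl]-4-hydroxy-3-methylfuran-2(5H)-one (target CNP0246504.1), via γ-hydroxy β-keto ester 35 (not isolated)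
Conditions: Bu4NF (2 equiv), THF, 0 °C to rt; then cold 0.5 M HCl to pH 2–3
Reagents that add atoms: none
Why: Fluoride desilylation frees the C5 alkoxide, which lactonises onto the methyl ester (5-exo-trig) and the β-keto lactone enolises to the tetronic acid; the C5–O bond is never broken, so (5R) is kept.

**Compound list**
1 | (R)-citronellal, (3R)-3,7-dimethyloct-6-enal | CC(C)=CCC[C@@H](C)CC=O | starting material
2 | (4R)-4,8-dimethylnona-1,7-diene | CC(C)=CCC[C@@H](C)CC=C | intermediate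
3 | 3-bromofuran | Brc1ccoc1 | starting material
4 | 9-[(4S)-4,8-dimethylnon-7-en-1-yl]-9-borabicyclo[3.3.1]nonane | CC(C)=CCC[C@@H](C)CCCB1C2CCCC1CCC2 | intermediate
5 | 3-[(4S)-4,8-dimethylnon-7-en-1-yl]furan | CC(C)=CCC[C@@H](C)CCCc1ccoc1 | intermediate
6 | (6S)-9-(furan-3-yl)-2,6-dimethylnonane-2,3-diol (both C3 epimers) | CC(C)(O)C(O)CC[C@@H](C)CCCc1ccoc1 | intermediate
7 | (4S)-7-(furan-3-yl)-4-methylheptanal | O=CCC[C@@H](C)CCCc1ccoc1 | intermediate
8 | (4S)-7-(furan-3-yl)-4-methylheptan-1-ol | OCCC[C@@H](C)CCCc1ccoc1 | intermediate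
9 | (4S)-7-(furan-3-yl)-4-methylheptyl 4-methylbenzenesulfonate | Cc1ccc(cc1)S(=O)(=O)OCCC[C@@H](C)CCCc1ccoc1 | intermediate
10 | 3-[(4R)-4-methylnon-8-yn-1-yl]furan | C#CCCC[C@@H](C)CCCc1ccoc1 | intermediate
11 | [(1E,6S)-9-(furan-3-yl)-2,6-dimethylnon-1-en-1-yl]dimethylalumane | C[Al](C)/C=C(\C)CCC[C@@H](C)CCCc1ccoc1 | intermediate
12 | 3-[(4S,8E)-9-iodo-4,8-dimethylnon-8-en-1-yl]furan | I/C=C(\C)CCC[C@@H](C)CCCc1ccoc1 | intermediate
13 | (4S)-4-benzyl-3-propanoyl-1,3-oxazolidin-2-one | CCC(=O)N1[C@@H](Cc2ccccc2)COC1=O | starting material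
14 | tert-butyl acrylate (tert-butyl prop-2-enoate) | C=CC(=O)OC(C)(C)C | starting material
15 | dichloro(isopropoxy)titanium (Z)-enolate of 13 | C/C=C(\O[Ti](Cl)(Cl)OC(C)C)N1[C@@H](Cc2ccccc2)COC1=O | intermediate
16 | tert-butyl (4R)-5-[(4S)-4-benzyl-2-oxo-1,3-oxazolidin-3-yl]-4-methyl-5-oxopentanoate | CC(C)(C)OC(=O)CC[C@@H](C)C(=O)N1[C@@H](Cc2ccccc2)COC1=O | intermediate
17 | tert-butyl (4R)-5-hydroxy-4-methylpentanoate | CC(C)(C)OC(=O)CC[C@@H](C)CO | intermediate
18 | tert-butyl (4R)-4-methyl-5-oxopentanoate | CC(C)(C)OC(=O)CC[C@@H](C)C=O | intermediate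
19 | tert-butyl (4R)-4-methylhex-5-ynoate | CC(C)(C)OC(=O)CC[C@@H](C)C#C | intermediate
20 | (4R)-4-methylhex-5-ynoic acid | OC(=O)CC[C@@H](C)C#C | intermediate
21 | (4R)-4-benzyl-1,3-oxazolidin-2-one | O=C1N[C@H](Cc2ccccc2)CO1 | starting material
22 | 2,2-dimethylpropanoic (4R)-4-methylhex-5-ynoic anhydride | CC(C)(C)C(=O)OC(=O)CC[C@@H](C)C#C | intermediate
23 | (4R)-4-benzyl-3-[(4R)-4-methylhex-5-ynoyl]-1,3-oxazolidin-2-one | O=C(CC[C@@H](C)C#C)N1[C@H](Cc2ccccc2)COC1=O | intermediate
24 | sodium (Z)-enolate of 23 | [Na+].[O-]/C(=C\C[C@@H](C)C#C)N1[C@H](Cc2ccccc2)COC1=O | intermediate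
25 | (4R)-4-benzyl-3-[(2R,4R)-2-hydroxy-4-methylhex-5-ynoyl]-1,3-oxazolidin-2-one | O=C([C@@H](C[C@@H](C)C#C)O)N1[C@H](Cc2ccccc2)COC1=O | intermediate
26 | methyl (2R,4R)-2-hydroxy-4-methylhex-5-ynoate | COC(=O)[C@@H](C[C@@H](C)C#C)O | intermediate
27 | methyl (2R,4R)-2-[(tert-butyldimethylsilyl)oxy]-4-methylhex-5-ynoate | COC(=O)[C@@H](C[C@@H](C)C#C)O[Si](C)(C)C(C)(C)C | intermediate
28 | methyl (2R,4R,5E)-2-[(tert-butyldimethylsilyl)oxy]-4-methyl-6-(4,4,5,5-tetramethyl-1,3,2-dioxaborolan-2-yl)hex-5-enoate | COC(=O)[C@@H](C[C@@H](C)/C=C/B1OC(C)(C)C(C)(C)O1)O[Si](C)(C)C(C)(C)C | intermediate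
29 | methyl (2R,4R,5E,7E,12R)-2-[(tert-butyldimethylsilyl)oxy]-15-(furan-3-yl)-4,8,12-trimethylpentadeca-5,7-dienoate | COC(=O)[C@@H](C[C@@H](C)/C=C/C=C(\C)CCC[C@@H](C)CCCc1ccoc1)O[Si](C)(C)C(C)(C)C | intermediate
30 | (2R,4R,5E,7E,12R)-2-[(tert-butyldimethylsilyl)oxy]-15-(furan-3-yl)-4,8,12-trimethylpentadeca-5,7-dienal | O=C[C@@H](C[C@@H](C)/C=C/C=C(\C)CCC[C@@H](C)CCCc1ccoc1)O[Si](C)(C)C(C)(C)C | intermediate
31 | methyl propanoate | CCC(=O)OC | starting material
32 | lithium 1-methoxyprop-1-en-1-olate (kinetic enolate of 31, methyl trans to OLi) | C/C=C(\OC)O[Li] | intermediate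
33 | methyl (4R,6R,7E,9E,14R)-4-[(tert-butyldimethylsilyl)oxy]-17-(furan-3-yl)-3-hydroxy-2,6,10,14-tetramethylheptadeca-7,9-dienoate (C2/C3 mixture) | COC(=O)C(C)C(O)[C@@H](C[C@@H](C)/C=C/C=C(\C)CCC[C@@H](C)CCCc1ccoc1)O[Si](C)(C)C(C)(C)C | intermediate
34 | methyl (4R,6R,7E,9E,14R)-4-[(tert-butyldimethylsilyl)oxy]-17-(furan-3-yl)-2,6,10,14-tetramethyl-3-oxoheptadeca-7,9-dienoate (C2 epimers) | COC(=O)C(C)C(=O)[C@@H](C[C@@H](C)/C=C/C=C(\C)CCC[C@@H](C)CCCc1ccoc1)O[Si](C)(C)C(C)(C)C | intermediate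
35 | methyl (4R,6R,7E,9E,14R)-17-(furan-3-yl)-4-hydroxy-2,6,10,14-tetramethyl-3-oxoheptadeca-7,9-dienoate (C2 epimers) | COC(=O)C(C)C(=O)[C@@H](C[C@@H](C)/C=C/C=C(\C)CCC[C@@H](C)CCCc1ccoc1)O | intermediate
36 | (5R)-5-[(2R,3E,5E,10R)-13-(furan-3-yl)-2,6,10-trimethyltrideca-3,5-dien-1-yl]-4-hydroxy-3-methylfuran-2(5H)-one | CC1=C(O)[C@@H](C[C@@H](C)/C=C/C=C(\C)CCC[C@@H](C)CCCc2ccoc2)OC1=O | target

**Totals and fallbacks**
Total step count: 22. Longest linear sequence: 15 steps (steps 8–22, from 13 and 14 to 36); the 7-step sequence from 1 to 12 joins at step 18.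

Step 3 (osmium-catalysed dihydroxylation beside the furan; over-oxidation of the furan is the danger). The fallback brings the furan in only after the oxidative cleavage. It sets out from diene 2: mCPBA (1.0 equiv, CH2Cl2, 0 °C) epoxidises only the trisubstituted alkene to 2,2-dimethyl-3-[(3R)-3-methylhex-5-en-1-yl]oxirane F1; HIO4·2H2O (THF/Et2O, 0 °C) cleaves it to (4R)-4-methylhept-6-enal F2; NaBH4 (MeOH, 0 °C) gives (4R)-4-methylhept-6-en-1-ol F3; hydroboration with 9-BBN (2.2 equiv, one equivalent being taken up by the hydroxyl group) and coupling with 3 under the conditions of step 2 then comes back to the route at alcohol 8.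

Step 18 (alkenyl–alkenyl Suzuki coupling; slow transmetalation or protodeboronation of the pinacol boronate would cost material from both fragments). The fallback is a Negishi coupling that sets out from alkyne 27 and iodide 12. Hydrozirconation of 27 with Cp2Zr(H)Cl (THF, rt) gives chlorobis(cyclopentadienyl)[(1E,3R,5R)-5-[(tert-butyldimethylsilyl)oxy]-6-methoxy-3-methyl-6-oxohex-1-en-1-yl]zirconium F4; ZnCl2 (THF, 0 °C) converts it into chloro[(1E,3R,5R)-5-[(tert-butyldimethylsilyl)oxy]-6-methoxy-3-methyl-6-oxohex-1-en-1-yl]zinc F5; Pd(PPh3)4 (5 mol %, THF, rt) couples this with 12 and comes back at diene ester 29.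

Step 20 (aldol on aldehyde 30, which is epimerisable at C5 and cannot be stored). The fallback is a crossed Claisen-type acylation that never passes through the aldehyde. It sets out from ester 29: MeONHMe·HCl and iPrMgCl (THF, –20 °C) give (2R,4R,5E,7E,12R)-2-[(tert-butyldimethylsilyl)oxy]-15-(furan-3-yl)-N-methoxy-N,4,8,12-tetramethylpentadeca-5,7-dienamide F6, which acylates lithium enolate 32 (3 equiv, THF, –78 to –30 °C) and so comes back to the route at β-keto ester 34, leaving out steps 19 to 21.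

**Further compounds**
F1 | step 3 | 2,2-dimethyl-3-[(3R)-3-methylhex-5-en-1-yl]oxirane (both oxirane epimers) | CC1(C)OC1CC[C@@H](C)CC=C
F2 | step 3 | (4R)-4-methylhept-6-enal | O=CCC[C@@H](C)CC=C
F3 | step 3 | (4R)-4-methylhept-6-en-1-ol | OCCC[C@@H](C)CC=C
F4 | step 18 | chlorobis(cyclopentadienyl)[(1E,3R,5R)-5-[(tert-butyldimethylsilyl)oxy]-6-methoxy-3-methyl-6-oxohex-1-en-1-yl]zirconium | COC(=O)[C@@H](C[C@@H](C)/C=C/[Zr](Cl)(C1C=CC=C1)C1C=CC=C1)O[Si](C)(C)C(C)(C)C
F5 | step 18 | chloro[(1E,3R,5R)-5-[(tert-butyldimethylsilyl)oxy]-6-methoxy-3-methyl-6-oxohex-1-en-1-yl]zinc | COC(=O)[C@@H](C[C@@H](C)/C=C/[Zn]Cl)O[Si](C)(C)C(C)(C)C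
F6 | step 20 | (2R,4R,5E,7E,12R)-2-[(tert-butyldimethylsilyl)oxy]-15-(furan-3-yl)-N-methoxy-N,4,8,12-tetramethylpentadeca-5,7-dienamide | CON(C)C(=O)[C@@H](C[C@@H](C)/C=C/C=C(\C)CCC[C@@H](C)CCCc1ccoc1)O[Si](C)(C)C(C)(C)C
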